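## Retrosynthetic overview

1. Target ⇐ removal of five TIPS ethers ⇐ Heck coupling of a (2S,3S)-5-bromo-2,3-diaryl-2,3-dihydrobenzofuran with a 3,5-bis(silyloxy)styrene (stilbene bond made last).
2. The dihydrofuran ring (the only ring built) ⇐ ring contraction of a six-membered 2,4-diaryl-3,4-dihydro-2H-1,3-benzoxazine: the NH is excised as N2 and the C2–C3 bond forms in its place.
3. Benzoxazine ⇐ condensation of an (S)-2-(α-aminobenzyl)phenol with 4-silyloxybenzaldehyde; the amine carbon (future C3) ⇐ aryl addition to an Ellman sulfinyl imine of 5-bromosalicylaldehyde.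
4. Aryl blocks ⇐ resorcinol (silylation, C–H borylation, vinylation) and 4-bromophenol (ortho-formylation for ring A; silylation/lithiation/formylation for ring B).
5. Ring order: temporary six-membered N,O-aminal first, then contraction to the five-membered O-heterocycle; all benzene rings are bought.

Assumption: silyl chlorides, the sulfinamide auxiliary, B2pin2, paraformaldehyde, DMF and the N-transfer reagent are treated as reagents; the numbered starting materials are resorcinol, 4-bromophenol and vinyl bromide.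

Abbreviations: TIPS = triisopropylsilyl. Reagent A = N-(benzyloxy)-N-(pivaloyloxy)-4-(trifluoromethyl)benzamide, CC(C)(C)C(=O)ON(OCc1ccccc1)C(=O)c1ccc(C(F)(F)F)cc1.

## Route

Step 1
Reactants: 1 resorcinol
Product: 2 1,3-bis(triisopropylsilyloxy)benzene
Conditions: TIPSCl (2.2 equiv), imidazole (4.4 equiv), DMF, rt
Reagents that add atoms: triisopropylsilyl chloride, CC(C)[Si](Cl)(C(C)C)C(C)C
Why: Imidazole-promoted O-silylation of both phenols gives bulky ethers that later steer the borylation and survive the base, acid, Rh and Pd steps.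

Step 2
Reactants: 2 1,3-bis(triisopropylsilyloxy)benzene
Product: 3 2-[3,5-bis(triisopropylsilyloxy)phenyl]-4,4,5,5-tetramethyl-1,3,2-dioxaborolane
Conditions: [Ir(cod)(OMe)]2 (1.5 mol%), 4,4'-di-tert-butyl-2,2'-bipyridine (3 mol%), B2pin2 (1.0 equiv), cyclohexane, 80 °C
Reagents that add atoms: bis(pinacolato)diboron, CC1(C)OB(OC1(C)C)B1OC(C)(C)C(C)(C)O1
Why: Sterically controlled Ir-catalysed aromatic C–H borylation occurs only at C5, the one C–H not next to an OTIPS group.

Step 3
Reactants: 4 4-bromophenol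
Product: 5 5-bromo-2-hydroxybenzaldehyde
Conditions: MgCl2 (1.5 equiv), Et3N (3.75 equiv), paraformaldehyde (6.8 equiv), MeCN, reflux; aq. HCl work-up
Reagents that add atoms: paraformaldehyde (formaldehyde), C=O
Why: Magnesium-phenoxide-directed ortho-formylation (Casnati–Skattebøl) is ortho-specific, the para position being blocked by Br, and a second formaldehyde oxidises the benzylic alkoxide to the aldehyde.

Step 4
Reactants: 5 5-bromo-2-hydroxybenzaldehyde
Product: 6 (E)-N-(5-bromo-2-hydroxybenzylidene)-2-methylpropane-2-sulfinamide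
Conditions: tert-butanesulfinamide (1.05 equiv, one enantiomer, chosen for the face required in step 5), Ti(OEt)4 (2 equiv), THF, rt
Reagents that add atoms: 2-methylpropane-2-sulfinamide, CC(C)(C)S(=O)N
Why: Ellman condensation with Ti(OEt)4 as Lewis acid and water scavenger gives the E-sulfinyl aldimine; no carbon stereocentre is formed yet.

Step 5
Reactants: 6 (E)-N-(5-bromo-2-hydroxybenzylidene)-2-methylpropane-2-sulfinamide, 3 2-[3,5-bis(triisopropylsilyloxy)phenyl]-4,4,5,5-tetramethyl-1,3,2-dioxaborolane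
Product: 8 (S)-2-{amino[3,5-bis(triisopropylsilyloxy)phenyl]methyl}-4-bromophenol, via sulfinamide adduct 7 (not isolated)
Conditions: 3 (1.3 equiv), [Rh(cod)(OH)]2 (2.5 mol%), 1,4-dioxane/H2O 10:1, 60 °C; then HCl (4 M in dioxane), MeOH, 0 °C; aq. NaHCO3
Reagents that add atoms: none
Why: Rh-catalysed 1,2-addition of the arylboronate to the N-sulfinyl aldimine (Ellman–Batey arylation) delivers the aryl group to the imine face syn to the sulfinyl oxygen of the auxiliary in the closed, O-coordinated transition state, the chosen enantiomer setting the carbinamine carbon as S, and HCl/MeOH then cleaves the N–S bond without touching the aryl TIPS ethers or the aryl bromide.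

Step 6
Reactants: 4 4-bromophenol
Product: 11 4-(triisopropylsilyloxy)benzaldehyde, via silyl ether 9 (not isolated), via aryllithium 10 (not isolated)
Conditions: NaH (1.05 equiv), THF, 0 °C; TIPSCl (1.0 equiv), rt; then n-BuLi (1.1 equiv), −78 °C; DMF (1.5 equiv), −78 °C to rt; aq. NH4Cl
Reagents that add atoms: triisopropylsilyl chloride, CC(C)[Si](Cl)(C(C)C)C(C)C; N,N-dimethylformamide, CN(C)C=O
Why: One-pot O-silylation, Br/Li exchange and Bouveault formylation; the only co-product of the silylation is inert NaCl, and a para-silyloxy aryllithium cannot undergo retro-Brook migration.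

Step 7
Reactants: 8 (S)-2-{amino[3,5-bis(triisopropylsilyloxy)phenyl]methyl}-4-bromophenol, 11 4-(triisopropylsilyloxy)benzaldehyde
Product: 16 (2S,3S)-5-bromo-2-[4-(triisopropylsilyloxy)phenyl]-3-[3,5-bis(triisopropylsilyloxy)phenyl]-2,3-dihydro-1-benzofuran, via Schiff base 12 (not isolated), via benzoxazine aminal 13 (not isolated), via isodiazene 14 (not isolated), via cis epimer 15 (not isolated)
Conditions: 11 (1.05 equiv), 4 Å MS, THF, rt; then N-(benzyloxy)-N-(pivaloyloxy)-4-(trifluoromethyl)benzamide (1.5 equiv), 45 °C; then TFA, CH2Cl2, 0 °C to rt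
Reagents that add atoms: none
Why: Proposed new method: the aminal NH of 13 (or the imine N of its open tautomer 12, which recloses onto the phenol after amination) is aminated by the anomeric amide to give isodiazene 14, which loses N2 stepwise to a singlet 1,5-biradical that has no β-hydrogen and can only recombine C2–C4, contracting the six-membered N,O-aminal to the dihydrofuran with retention at the benzylic carbon (it becomes C3, S), while C2 is converged to trans by the final acid equilibration through reversible C2–O ionisation; the closest known reaction types are nitrogen deletion of secondary amines via isodiazenes (anomeric amide reagents) and the stereoretentive contraction of 1-amino-2,6-diarylpiperidines and 2-arylpyrrolidines to carbocycles, here extended for the first time to a ring-chain tautomeric N,O-aminal to make an O-heterocycle.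

Step 8
Reactants: 3 2-[3,5-bis(triisopropylsilyloxy)phenyl]-4,4,5,5-tetramethyl-1,3,2-dioxaborolane, 17 vinyl bromide
Product: 18 1-ethenyl-3,5-bis(triisopropylsilyloxy)benzene
Conditions: 17 (1 M in THF, 2.5 equiv), Pd(dppf)Cl2 (3 mol%), K3PO4 (3 equiv), THF/H2O, 65 °C, sealed tube
Reagents that add atoms: none
Why: Suzuki–Miyaura coupling of an aryl pinacol boronate with a vinyl halide is routine and the TIPS aryl ethers tolerate aqueous phosphate.

Step 9
Reactants: 16 (2S,3S)-5-bromo-2-[4-(triisopropylsilyloxy)phenyl]-3-[3,5-bis(triisopropylsilyloxy)phenyl]-2,3-dihydro-1-benzofuran, 18 1-ethenyl-3,5-bis(triisopropylsilyloxy)benzene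
Product: 19 (2S,3S)-5-{(E)-2-[3,5-bis(triisopropylsilyloxy)phenyl]ethenyl}-2-[4-(triisopropylsilyloxy)phenyl]-3-[3,5-bis(triisopropylsilyloxy)phenyl]-2,3-dihydro-1-benzofuran
Conditions: 18 (1.3 equiv), Pd(P(t-Bu)3)2 (5 mol%), Cy2NMe (1.5 equiv), 1,4-dioxane, 60 °C
Reagents that add atoms: none
Why: Mizoroki–Heck coupling (syn insertion, syn β-hydride elimination) gives the E-stilbene only and does not touch the two ring stereocentres.

Step 10
Reactants: 19 (2S,3S)-5-{(E)-2-[3,5-bis(triisopropylsilyloxy)phenyl]ethenyl}-2-[4-(triisopropylsilyloxy)phenyl]-3-[3,5-bis(triisopropylsilyloxy)phenyl]-2,3-dihydro-1-benzofuran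
Product: 20 (2S,3S)-trans-δ-viniferin
Conditions: TBAF (6 equiv), AcOH (6 equiv), THF, 0 °C to rt, dark, argon
Reagents that add atoms: none
Why: Acetic-acid-buffered fluoride desilylation frees the five phenols without strongly basic phenoxide conditions, so the oxidation-prone stilbene polyphenol and the thermodynamically preferred trans ring survive.

## Compound list

1 | resorcinol | Oc1cccc(O)c1 | starting material
2 | 1,3-bis(triisopropylsilyloxy)benzene | CC(C)[Si](C(C)C)(C(C)C)Oc1cccc(O[Si](C(C)C)(C(C)C)C(C)C)c1 | intermediate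
3 | 2-[3,5-bis(triisopropylsilyloxy)phenyl]-4,4,5,5-tetramethyl-1,3,2-dioxaborolane | CC(C)[Si](C(C)C)(C(C)C)Oc1cc(O[Si](C(C)C)(C(C)C)C(C)C)cc(B2OC(C)(C)C(C)(C)O2)c1 | intermediate
4 | 4-bromophenol | Oc1ccc(Br)cc1 | starting material
5 | 5-bromo-2-hydroxybenzaldehyde | O=Cc1cc(Br)ccc1O | intermediate
6 | (E)-N-(5-bromo-2-hydroxybenzylidene)-2-methylpropane-2-sulfinamide (one enantiomer; configuration at sulfur not encoded in the SMILES of 6, 7 or the free auxiliary) | CC(C)(C)S(=O)/N=C/c1cc(Br)ccc1O | intermediate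
7 | N-{(S)-(5-bromo-2-hydroxyphenyl)[3,5-bis(triisopropylsilyloxy)phenyl]methyl}-2-methylpropane-2-sulfinamide | CC(C)(C)S(=O)N[C@H](c1cc(Br)ccc1O)c1cc(O[Si](C(C)C)(C(C)C)C(C)C)cc(O[Si](C(C)C)(C(C)C)C(C)C)c1 | intermediate (not isolated)
8 | (S)-2-{amino[3,5-bis(triisopropylsilyloxy)phenyl]methyl}-4-bromophenol | N[C@H](c1cc(Br)ccc1O)c1cc(O[Si](C(C)C)(C(C)C)C(C)C)cc(O[Si](C(C)C)(C(C)C)C(C)C)c1 | intermediate
9 | (4-bromophenoxy)triisopropylsilane | CC(C)[Si](C(C)C)(C(C)C)Oc1ccc(Br)cc1 | intermediate (not isolated)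
10 | [4-(triisopropylsilyloxy)phenyl]lithium | [Li]c1ccc(O[Si](C(C)C)(C(C)C)C(C)C)cc1 | intermediate (not isolated)
11 | 4-(triisopropylsilyloxy)benzaldehyde | O=Cc1ccc(O[Si](C(C)C)(C(C)C)C(C)C)cc1 | intermediate
12 | (S,E)-4-bromo-2-{[3,5-bis(triisopropylsilyloxy)phenyl]({[4-(triisopropylsilyloxy)phenyl]methylidene}amino)methyl}phenol (open Schiff-base tautomer) | CC(C)[Si](C(C)C)(C(C)C)Oc1ccc(/C=N/[C@H](c2cc(Br)ccc2O)c2cc(O[Si](C(C)C)(C(C)C)C(C)C)cc(O[Si](C(C)C)(C(C)C)C(C)C)c2)cc1 | intermediate (not isolated)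
13 | (4S)-6-bromo-2-[4-(triisopropylsilyloxy)phenyl]-4-[3,5-bis(triisopropylsilyloxy)phenyl]-3,4-dihydro-2H-1,3-benzoxazine (both C2 epimers, equilibrating through 12) | CC(C)[Si](C(C)C)(C(C)C)Oc1ccc(C2N[C@@H](c3cc(O[Si](C(C)C)(C(C)C)C(C)C)cc(O[Si](C(C)C)(C(C)C)C(C)C)c3)c3cc(Br)ccc3O2)cc1 | intermediate (not isolated)
14 | N-isodiazene (1,1-diazene) of 13, (4S), both C2 epimers | CC(C)[Si](C(C)C)(C(C)C)Oc1ccc(C2Oc3ccc(Br)cc3[C@H](c3cc(O[Si](C(C)C)(C(C)C)C(C)C)cc(O[Si](C(C)C)(C(C)C)C(C)C)c3)[N+]2=[N-])cc1 | intermediate (not isolated)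
15 | (2R,3S)-5-bromo-2-[4-(triisopropylsilyloxy)phenyl]-3-[3,5-bis(triisopropylsilyloxy)phenyl]-2,3-dihydro-1-benzofuran (cis) | CC(C)[Si](C(C)C)(C(C)C)Oc1ccc([C@@H]2Oc3ccc(Br)cc3[C@@H]2c2cc(O[Si](C(C)C)(C(C)C)C(C)C)cc(O[Si](C(C)C)(C(C)C)C(C)C)c2)cc1 | intermediate (not isolated)
16 | (2S,3S)-5-bromo-2-[4-(triisopropylsilyloxy)phenyl]-3-[3,5-bis(triisopropylsilyloxy)phenyl]-2,3-dihydro-1-benzofuran (trans) | CC(C)[Si](C(C)C)(C(C)C)Oc1ccc([C@H]2Oc3ccc(Br)cc3[C@@H]2c2cc(O[Si](C(C)C)(C(C)C)C(C)C)cc(O[Si](C(C)C)(C(C)C)C(C)C)c2)cc1 | intermediate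
17 | vinyl bromide (bromoethene) | C=CBr | starting material
18 | 1-ethenyl-3,5-bis(triisopropylsilyloxy)benzene | C=Cc1cc(O[Si](C(C)C)(C(C)C)C(C)C)cc(O[Si](C(C)C)(C(C)C)C(C)C)c1 | intermediate
19 | (2S,3S)-5-{(E)-2-[3,5-bis(triisopropylsilyloxy)phenyl]ethenyl}-2-[4-(triisopropylsilyloxy)phenyl]-3-[3,5-bis(triisopropylsilyloxy)phenyl]-2,3-dihydro-1-benzofuran | CC(C)[Si](C(C)C)(C(C)C)Oc1ccc([C@H]2Oc3ccc(/C=C/c4cc(O[Si](C(C)C)(C(C)C)C(C)C)cc(O[Si](C(C)C)(C(C)C)C(C)C)c4)cc3[C@@H]2c2cc(O[Si](C(C)C)(C(C)C)C(C)C)cc(O[Si](C(C)C)(C(C)C)C(C)C)c2)cc1 | intermediate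
20 | (2S,3S)-trans-δ-viniferin | Oc1ccc([C@H]2Oc3ccc(/C=C/c4cc(O)cc(O)c4)cc3[C@@H]2c2cc(O)cc(O)c2)cc1 | target

## Summary

Total step count: 10.
Longest linear sequence: 6 steps (1 → 2 → 3 → 8 → 16 → 19 → 20, steps 1, 2, 5, 7, 9, 10; the branch from 4 through steps 3, 4, 5, 7, 9, 10 is equally long).

Three steps most likely to fail:

**Step 7 (proposed ring contraction).** Risks are slow N-amination of the hindered aminal, consumption of the reagent by the open tautomer, and loss of configuration at the benzylic carbon if the biradical relaxes or the isodiazene fragments heterolytically. The ee of 16 is checked by chiral HPLC before going on.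
Fallback with known chemistry (enantioselective donor/donor carbene C–H insertion), setting out from 5 (with 11 and 3) and coming back at 16:
- Aldehyde 11 is reduced with NaBH4 to [4-(triisopropylsilyloxy)phenyl]methanol F1.
- Mitsunobu etherification of phenol 5 with F1 (PPh3, DIAD) gives 5-bromo-2-{[4-(triisopropylsilyloxy)phenyl]methoxy}benzaldehyde F2.
- [Rh(cod)(OH)]2-catalysed addition of boronate 3 gives racemic (5-bromo-2-{[4-(triisopropylsilyloxy)phenyl]methoxy}phenyl)[3,5-bis(triisopropylsilyloxy)phenyl]methanol F3.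
- MnO2 oxidation gives (5-bromo-2-{[4-(triisopropylsilyloxy)phenyl]methoxy}phenyl)[3,5-bis(triisopropylsilyloxy)phenyl]methanone F4.
- Hydrazine hydrate gives its hydrazone F5.
- MnO2 oxidation to the diaryldiazomethane F6 (used in solution) and Rh2(S-PTAD)4 or Rh2(R-PTAD)4 (the antipode that gives 3S) effects insertion into the benzylic ether C–H bond to give the cis dihydrobenzofuran 15.
- The same TFA treatment converts 15 into 16.

**Step 5 (aryl addition to the free-phenol sulfinyl imine).** Risks are low reactivity of the pinacol boronate under base-free Rh conditions and an uncertain sense of induction with the ortho-OH (closed versus open transition state). The configuration of 8 is confirmed by X-ray of a salt before going on.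
Fallback under catalyst control, setting out from 5 and 3 and coming back at 8:
- [Rh(cod)(OH)]2-catalysed addition of 3 to the aldehyde of 5 gives racemic (5-bromo-2-hydroxyphenyl)[3,5-bis(triisopropylsilyloxy)phenyl]methanol F7.
- MnO2 oxidation gives (5-bromo-2-hydroxyphenyl)[3,5-bis(triisopropylsilyloxy)phenyl]methanone F8.
- Ru-catalysed direct asymmetric reductive amination of this ortho-hydroxy diaryl ketone (Ru(OAc)2 with the C3-TunePhos enantiomer that gives S, NH4OAc, H2, CF3CH2OH) gives amine 8.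

**Step 9 (late Heck coupling).** Risks are sluggish oxidative addition of the electron-rich bromide, polymerisation of styrene 18, and partial silyl loss on heating.
Fallback, setting out from 16 and coming back at 19:
- Suzuki–Miyaura vinylation of 16 with potassium vinyltrifluoroborate (Pd(dppf)Cl2, Cs2CO3, THF/H2O) gives (2S,3S)-5-ethenyl-2-[4-(triisopropylsilyloxy)phenyl]-3-[3,5-bis(triisopropylsilyloxy)phenyl]-2,3-dihydro-1-benzofuran F9.
- Olefin cross-metathesis of F9 with excess 18 (second-generation Hoveyda–Grubbs catalyst, CH2Cl2, 40 °C) gives the E-stilbene 19.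

Further compounds
F1 | step 7 | [4-(triisopropylsilyloxy)phenyl]methanol | OCc1ccc(O[Si](C(C)C)(C(C)C)C(C)C)cc1
F2 | step 7 | 5-bromo-2-{[4-(triisopropylsilyloxy)phenyl]methoxy}benzaldehyde | O=Cc1cc(Br)ccc1OCc1ccc(O[Si](C(C)C)(C(C)C)C(C)C)cc1
F3 | step 7 | rac-(5-bromo-2-{[4-(triisopropylsilyloxy)phenyl]methoxy}phenyl)[3,5-bis(triisopropylsilyloxy)phenyl]methanol | OC(c1cc(Br)ccc1OCc1ccc(O[Si](C(C)C)(C(C)C)C(C)C)cc1)c1cc(O[Si](C(C)C)(C(C)C)C(C)C)cc(O[Si](C(C)C)(C(C)C)C(C)C)c1
F4 | step 7 | (5-bromo-2-{[4-(triisopropylsilyloxy)phenyl]methoxy}phenyl)[3,5-bis(triisopropylsilyloxy)phenyl]methanone | O=C(c1cc(Br)ccc1OCc1ccc(O[Si](C(C)C)(C(C)C)C(C)C)cc1)c1cc(O[Si](C(C)C)(C(C)C)C(C)C)cc(O[Si](C(C)C)(C(C)C)C(C)C)c1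
F5 | step 7 | hydrazone of F4 (E/Z mixture) | NN=C(c1cc(Br)ccc1OCc1ccc(O[Si](C(C)C)(C(C)C)C(C)C)cc1)c1cc(O[Si](C(C)C)(C(C)C)C(C)C)cc(O[Si](C(C)C)(C(C)C)C(C)C)c1
F6 | step 7 | (5-bromo-2-{[4-(triisopropylsilyloxy)phenyl]methoxy}phenyl)[3,5-bis(triisopropylsilyloxy)phenyl]diazomethane | [N-]=[N+]=C(c1cc(Br)ccc1OCc1ccc(O[Si](C(C)C)(C(C)C)C(C)C)cc1)c1cc(O[Si](C(C)C)(C(C)C)C(C)C)cc(O[Si](C(C)C)(C(C)C)C(C)C)c1
F7 | step 5 | rac-(5-bromo-2-hydroxyphenyl)[3,5-bis(triisopropylsilyloxy)phenyl]methanol | OC(c1cc(Br)ccc1O)c1cc(O[Si](C(C)C)(C(C)C)C(C)C)cc(O[Si](C(C)C)(C(C)C)C(C)C)c1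
F8 | step 5 | (5-bromo-2-hydroxyphenyl)[3,5-bis(triisopropylsilyloxy)phenyl]methanone | O=C(c1cc(Br)ccc1O)c1cc(O[Si](C(C)C)(C(C)C)C(C)C)cc(O[Si](C(C)C)(C(C)C)C(C)C)c1
F9 | step 9 | (2S,3S)-5-ethenyl-2-[4-(triisopropylsilyloxy)phenyl]-3-[3,5-bis(triisopropylsilyloxy)phenyl]-2,3-dihydro-1-benzofuran | CC(C)[Si](C(C)C)(C(C)C)Oc1ccc([C@H]2Oc3ccc(C=C)cc3[C@@H]2c2cc(O[Si](C(C)C)(C(C)C)C(C)C)cc(O[Si](C(C)C)(C(C)C)C(C)C)c2)cc1
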